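The quinone ring is numbered C1 (C=O), C2 (C–OH), C3 (side chain), C4 (C=O), C5 (C–OMe), C6 (C–H). It is the bis-enol of a cyclohexane-1,2,4,5-tetraone: two vicinal dicarbonyl pairs, C1/C2 and C4/C5, linked through C3 and C6. A double Claisen annulation therefore closes the ring from two open-chain 1,2-dicarbonyl halves. Both α-carbons of a 2,3-diketone that already carries the (R)-configured, silyl-protected side chain attack the two carbonyl carbons of dimethyl oxalate, forming C3–C4 and C5–C6 at the final oxidation level. Regioselective O-methylation at C5, desilylation and acetylation finish the route; the stereocentre derives from (R)-epichlorohydrin.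

Key step: step 5

Remark: compounds 12–16 are drawn as the 2-hydroxy-1,4-benzoquinone tautomers, and the ring numbering above is used throughout.

Step 1
Reactants: 1 decylmagnesium bromide; 2 (R)-epichlorohydrin
Product: 4 (2R)-2-undecyloxirane, via (2R)-1-chlorotridecan-2-ol 3 (not isolated)
Conditions: CuI (10 mol %), THF, −40 → 0 °C; then 4 M aq. NaOH, MeOH, rt (same flask)
Reagents that add atoms: none
Why: Copper-catalysed Grignard opening of the oxirane at its unsubstituted carbon (SN2) followed by intramolecular Williamson closure of the chlorohydrin breaks no bond at the stereocentre, so the (R) centre of 2 should pass unchanged into 4.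

Step 2
Reactants: 4 (2R)-2-undecyloxirane; 5 but-2-yne
Product: 7 (6R)-heptadec-2-yn-6-ol, via but-2-yn-1-yllithium 6 (not isolated)
Conditions: 5 (2 equiv), n-BuLi (1.5 equiv), TMEDA, THF, −78 → 0 °C; then 4, −78 °C → rt; H2O
Reagents that add atoms: none
Why: Propargylic lithiation of 5 and SN2 opening of the terminal epoxide at its CH2 carbon by the propargyl terminus of the organolithium (epoxide alkylation) should give the internal alkyne without touching the carbinol centre.

Step 3
Reactants: 7 (6R)-heptadec-2-yn-6-ol
Product: 8 (6R)-6-[(triisopropylsilyl)oxy]heptadec-2-yne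
Conditions: TIPSOTf (1.3 equiv), 2,6-lutidine, CH2Cl2, 0 °C → rt
Reagents that add atoms: triisopropylsilyl trifluoromethanesulfonate, CC(C)[Si](C(C)C)(C(C)C)OS(=O)(=O)C(F)(F)F
Why: Silylation of the secondary alcohol with a silyl triflate and a hindered pyridine base installs an ether chosen to withstand methoxide (step 5) and dilute acidic methanol (step 6).

Step 4
Reactants: 8 (6R)-6-[(triisopropylsilyl)oxy]heptadec-2-yne
Product: 9 (6R)-6-[(triisopropylsilyl)oxy]heptadecane-2,3-dione
Conditions: RuCl3·xH2O (3 mol %), NaIO4 (2.5 equiv), NaHCO3, MeCN/EtOAc/H2O, 0 °C → rt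
Reagents that add atoms: sodium periodate (oxygen source, relayed by RuO4), [Na+].[O-]I(=O)(=O)=O
Why: RuO4 generated in situ oxidises the internal dialkyl alkyne to the 1,2-diketone, while the silyl ether and the saturated chain are inert and the buffered biphasic medium limits oxidative cleavage.

Step 5
Reactants: 9 (6R)-6-[(triisopropylsilyl)oxy]heptadecane-2,3-dione; 10 dimethyl oxalate
Product: 12 2,5-dihydroxy-3-[(2R)-2-[(triisopropylsilyl)oxy]tridecyl]-1,4-benzoquinone, via trioxo ester 11 (not isolated)
Conditions: NaOMe (3.5 equiv), 10 (1.5 equiv), MeOH/THF, 9 added slowly at 0 °C, then 50 °C; 1 M HCl to pH 2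
Reagents that add atoms: none
Why: Methoxide enolises 9 at its methyl carbon, which is acylated by the non-enolisable, highly electrophilic diester 10 to give the 2,4,5-trioxo ester 11 as its enolate; the enolate at the diketone's C4 then attacks the remaining ester carbonyl, and loss of the second methoxide gives the cyclohexane-1,2,4,5-tetraone, held as the dianion of the 2,5-dihydroxyquinone until acidification. The closest known reaction types are the Claisen oxalylation of methyl ketones and the base-mediated cyclisation of 2-oxo esters to 3,6-dialkyl-2,5-dihydroxybenzoquinones, whose ring-closing event is the same attack of a 1,2-diketone α-carbon on a 2-oxo ester. The six-membered ring closes in a Dieckmann-type 6-(enolendo)-exo-trig mode. No stereocentre is formed, and the silyloxy-bearing carbon is not α to any carbonyl and cannot epimerise. The step needs crossed Claisen acylation to outrun aldol self-condensation of the diketone and C-acylation to prevail over O-acylation, which slow addition of 9 to excess 10, the reversibility of aldol and O-acylation under methoxide and the irreversible formation of the vinylogous dicarboxylate dianion should secure. The ring constitution is unambiguous because either order of the two acylations converges on the same tetraone.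

Step 6
Reactants: 12 2,5-dihydroxy-3-[(2R)-2-[(triisopropylsilyl)oxy]tridecyl]-1,4-benzoquinone
Product: 13 2-hydroxy-5-methoxy-3-[(2R)-2-[(triisopropylsilyl)oxy]tridecyl]-1,4-benzoquinone
Conditions: MeOH, H2SO4 (cat.), rt
Reagents that add atoms: methanol, CO
Why: In this vinylogous Fischer esterification methanol adds at the unhindered C5 (flanked by C6–H) and water leaves, whereas the C2 hydroxyl next to the branched side chain is hindered and its ether would be twisted out of conjugation, so the C5 monoether should be both the kinetic and the thermodynamic product.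

Step 7
Reactants: 13 2-hydroxy-5-methoxy-3-[(2R)-2-[(triisopropylsilyl)oxy]tridecyl]-1,4-benzoquinone
Product: 14 2-hydroxy-3-[(2R)-2-hydroxytridecyl]-5-methoxy-1,4-benzoquinone
Conditions: HF·pyridine, pyridine/THF, 0 °C → rt
Reagents that add atoms: none
Why: Fluoride-mediated desilylation driven by Si–F bond formation under buffered conditions should free the secondary alcohol without affecting the quinone, the vinylogous methyl ester or the stereocentre.

Step 8
Reactants: 14 2-hydroxy-3-[(2R)-2-hydroxytridecyl]-5-methoxy-1,4-benzoquinone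
Product: 16 (2R)-1-(2-hydroxy-5-methoxy-3,6-dioxocyclohexa-1,4-dien-1-yl)tridecan-2-yl acetate, via diacetate 15 (not isolated)
Conditions: Ac2O (3 equiv), pyridine, DMAP (cat.), CH2Cl2, 0 °C → rt; then MeOH, aq. NaHCO3, 0 °C
Reagents that add atoms: acetic anhydride, CC(=O)OC(C)=O
Why: DMAP-catalysed O-acylation acetylates both hydroxyls, and the quinonyl acetate of 15, a vinylogous mixed anhydride, should then be cleaved selectively by bicarbonate-buffered methanolysis while the secondary alkyl acetate survives with its configuration intact.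

Compound list
1 | decylmagnesium bromide | CCCCCCCCCC[Mg]Br | starting material
2 | (R)-epichlorohydrin, (2R)-2-(chloromethyl)oxirane | ClC[C@H]1CO1 | starting material
3 | (2R)-1-chlorotridecan-2-ol | ClC[C@H](O)CCCCCCCCCCC | intermediate
4 | (2R)-2-undecyloxirane | CCCCCCCCCCC[C@@H]1CO1 | intermediate
5 | but-2-yne | CC#CC | starting material
6 | but-2-yn-1-yllithium | [Li]CC#CC | intermediate
7 | (6R)-heptadec-2-yn-6-ol | CC#CCC[C@H](O)CCCCCCCCCCC | intermediate
8 | (6R)-6-[(triisopropylsilyl)oxy]heptadec-2-yne | CC#CCC[C@H](O[Si](C(C)C)(C(C)C)C(C)C)CCCCCCCCCCC | intermediate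
9 | (6R)-6-[(triisopropylsilyl)oxy]heptadecane-2,3-dione | CC(=O)C(=O)CC[C@H](O[Si](C(C)C)(C(C)C)C(C)C)CCCCCCCCCCC | intermediate
10 | dimethyl oxalate | COC(=O)C(=O)OC | starting material
11 | methyl (8R)-2,4,5-trioxo-8-[(triisopropylsilyl)oxy]nonadecanoate | COC(=O)C(=O)CC(=O)C(=O)CC[C@H](O[Si](C(C)C)(C(C)C)C(C)C)CCCCCCCCCCC | intermediate
12 | 2,5-dihydroxy-3-[(2R)-2-[(triisopropylsilyl)oxy]tridecyl]-1,4-benzoquinone | CCCCCCCCCCC[C@H](CC1=C(O)C(=O)C=C(O)C1=O)O[Si](C(C)C)(C(C)C)C(C)C | intermediate
13 | 2-hydroxy-5-methoxy-3-[(2R)-2-[(triisopropylsilyl)oxy]tridecyl]-1,4-benzoquinone | CCCCCCCCCCC[C@H](CC1=C(O)C(=O)C=C(OC)C1=O)O[Si](C(C)C)(C(C)C)C(C)C | intermediate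
14 | 2-hydroxy-3-[(2R)-2-hydroxytridecyl]-5-methoxy-1,4-benzoquinone | CCCCCCCCCCC[C@H](CC1=C(O)C(=O)C=C(OC)C1=O)O | intermediate
15 | (2R)-1-(2-acetoxy-5-methoxy-3,6-dioxocyclohexa-1,4-dien-1-yl)tridecan-2-yl acetate | CCCCCCCCCCC[C@H](CC1=C(OC(C)=O)C(=O)C=C(OC)C1=O)OC(C)=O | intermediate
16 | (2R)-1-(2-hydroxy-5-methoxy-3,6-dioxocyclohexa-1,4-dien-1-yl)tridecan-2-yl acetate | CCCCCCCCCCC[C@H](CC1=C(O)C(=O)C=C(OC)C1=O)OC(C)=O | target

Total step count: 8. Longest linear sequence: 8 steps (1/2 → 4 → 7 → 8 → 9 → 12 → 13 → 14 → 16).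

Steps most likely to fail

Step 5. Aldol self-condensation of the diketone and retro-Claisen fragmentation of the polycarbonyl intermediates may outpace the double acylation. The fallback abandons the ring construction and sets out from 4. Commercial 1,2,4,5-tetramethoxybenzene is lithiated (n-BuLi, TMEDA, THF, 0 °C) and the aryllithium opens 4 at its CH2 carbon (BF3·OEt2, −78 °C) to give (2R)-1-(2,3,5,6-tetramethoxyphenyl)tridecan-2-ol F1. Acetylation (Ac2O, pyridine, DMAP) gives (2R)-1-(2,3,5,6-tetramethoxyphenyl)tridecan-2-yl acetate F2. Oxidative demethylation with (NH4)2Ce(NO3)6 in MeCN/H2O should give (2R)-1-(2,5-dimethoxy-3,6-dioxocyclohexa-1,4-dien-1-yl)tridecan-2-yl acetate F3. Regioselective hydrolysis of the twisted, less conjugated C2 methoxy group next to the side chain (dilute HClO4, THF, 0 °C → rt) comes back to the route at 16.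

Step 2. The ambident propargyl/allenyl lithium reagent may react through its allenyl terminus, and base may shift the triple bond. The fallback sets out from 4 and uses a silyl-blocked propargyl anion. 1-(Trimethylsilyl)propyne is lithiated (n-BuLi, TMEDA, THF, −78 → 0 °C) and opens 4 to give (5R)-1-(trimethylsilyl)hexadec-1-yn-5-ol F4. Silylation (TIPSOTf, 2,6-lutidine) gives (5R)-5-[(triisopropylsilyl)oxy]-1-(trimethylsilyl)hexadec-1-yne F5. K2CO3 in MeOH removes the alkynyl silane to give (5R)-5-[(triisopropylsilyl)oxy]hexadec-1-yne F6. Deprotonation with n-BuLi (THF, −78 °C) and methylation with MeI comes back to the route at 8.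

Step 6. Discrimination between the two enolic hydroxyls may be incomplete, giving etherification at C2 or at both positions. The fallback sets out from 12 and reverses the logic: over-methylate, then unmask selectively. Exhaustive O-methylation (TMSCHN2, MeOH/toluene, 0 °C → rt) gives 2,5-dimethoxy-3-[(2R)-2-[(triisopropylsilyl)oxy]tridecyl]-1,4-benzoquinone F7. Selective hydrolysis of the hindered, out-of-plane C2 methoxy group (dilute HClO4, THF, 0 °C) comes back to the route at 13.

Further compounds
F1 | step 5 | (2R)-1-(2,3,5,6-tetramethoxyphenyl)tridecan-2-ol | CCCCCCCCCCC[C@H](Cc1c(OC)c(OC)cc(OC)c1OC)O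
F2 | step 5 | (2R)-1-(2,3,5,6-tetramethoxyphenyl)tridecan-2-yl acetate | CCCCCCCCCCC[C@H](Cc1c(OC)c(OC)cc(OC)c1OC)OC(C)=O
F3 | step 5 | (2R)-1-(2,5-dimethoxy-3,6-dioxocyclohexa-1,4-dien-1-yl)tridecan-2-yl acetate | CCCCCCCCCCC[C@H](CC1=C(OC)C(=O)C=C(OC)C1=O)OC(C)=O
F4 | step 2 | (5R)-1-(trimethylsilyl)hexadec-1-yn-5-ol | C[Si](C)(C)C#CCC[C@H](O)CCCCCCCCCCC
F5 | step 2 | (5R)-5-[(triisopropylsilyl)oxy]-1-(trimethylsilyl)hexadec-1-yne | C[Si](C)(C)C#CCC[C@H](O[Si](C(C)C)(C(C)C)C(C)C)CCCCCCCCCCC
F6 | step 2 | (5R)-5-[(triisopropylsilyl)oxy]hexadec-1-yne | C#CCC[C@H](O[Si](C(C)C)(C(C)C)C(C)C)CCCCCCCCCCC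
F7 | step 6 | 2,5-dimethoxy-3-[(2R)-2-[(triisopropylsilyl)oxy]tridecyl]-1,4-benzoquinone | CCCCCCCCCCC[C@H](CC1=C(OC)C(=O)C=C(OC)C1=O)O[Si](C(C)C)(C(C)C)C(C)C
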